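**Retrosynthetic overview**

1. The target is all-E (3S,4S,3'S,4'S)-7,8-didehydro-β,β-carotene-3,4,3',4'-tetrol, with both 3,4-diols trans. The C-4/C-4' carbinols come from hydroxyl-directed reduction of the 3,3'-dihydroxy-4,4'-dione, and the C-3/C-3' hydroxyls from enolate oxidation of the 4,4'-dione.
2. Key disconnection: both C-6–C-7 bonds and both C-5=C-6 ring bonds are cut at once. The 4,4'-dione comes from a C22 iodo-polyenyne (as its dilithio derivative) and two molecules of a C9 enol lactone, in a double Fujimoto–Belleau-type annulation.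
3. The C22 chain comes from the C10 dialdehyde and two C6 allylic tributylphosphonium ylides (E-selective Wittig), both made from one enynol.
4. The enol lactone comes from 2,2-dimethylhept-5-ynoic acid (gold-catalysed cycloisomerisation), itself from isobutyric acid and 5-bromopent-2-yne.
5. Ring order: the carbon skeleton stays acyclic until the key step, in which ring A (alkyne end) and ring B (alkene end) close together; no ring is formed afterwards.

Assumption: the (+)-(2R,8aS) antipode of the camphorsulfonyl oxaziridine is taken to give the 3S configuration; if the induction proves opposite, its commercial mirror image is used in the same way.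

All polyene steps (6 to 10) are run under argon in the dark.

**Route**

Step 1
Reactants: 1 isobutyric acid; 2 5-bromopent-2-yne
Product: 4 2,2-dimethylhept-5-ynoic acid, via isobutyric acid dianion 3 (not isolated)
Conditions: LiN(i-Pr)2 (2.1 equiv), THF, 0 → 45 °C; then 2, DMPU, 0 °C → rt; aq. HCl
Reagents that add atoms: none
Why: α-Alkylation of a carboxylic acid dianion, in which the hindered but strongly nucleophilic dianion displaces the primary homopropargylic bromide; no stereocentre is formed.

Step 2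
Reactants: 4 2,2-dimethylhept-5-ynoic acid
Product: 5 (6Z)-6-ethylidene-3,3-dimethyloxan-2-one
Conditions: AuCl (5 mol %), K2CO3 (10 mol %), MeCN, rt
Reagents that add atoms: none
Why: Gold-catalysed 6-exo-dig cycloisomerisation of a 5-alkynoic acid (anti-oxyauration, then protodeauration) gives the exocyclic Z-enol lactone, helped by the gem-dimethyl group, and fixes the enol double bond towards the future C-5.

Step 3
Reactants: 6 (2E)-3-methylpent-2-en-4-yn-1-ol
Product: 8 tributyl[(2E)-3-methylpent-2-en-4-yn-1-yl]phosphonium bromide, via enynyl bromide 7 (not isolated)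
Conditions: PBr3 (0.4 equiv), Et2O, −20 → 0 °C; aq. NaHCO3 wash; then n-Bu3P, MeCN, rt
Reagents that add atoms: phosphorus tribromide, BrP(Br)Br; tributylphosphine, CCCCP(CCCC)CCCC
Why: SN2 bromination of the primary allylic alcohol followed by quaternisation of the phosphine (phosphonium salt formation) leaves the trisubstituted E double bond and the terminal alkyne untouched.

Step 4
Reactants: 6 (2E)-3-methylpent-2-en-4-yn-1-ol
Product: 10 (2E,4E)-5-iodo-3-methylpenta-2,4-dien-1-ol, via stannyl dienol 9 (not isolated)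
Conditions: n-Bu3SnH, PdCl2(PPh3)2 (2 mol %), THF, 0 °C; then I2, CH2Cl2, 0 °C
Reagents that add atoms: iodine, [I][I]
Why: Palladium-catalysed syn-hydrostannation puts tin on the unhindered alkyne terminus with E geometry and iododestannylation proceeds with retention, so the 4E vinyl iodide results (hydrostannation–iodination).

Step 5
Reactants: 10 (2E,4E)-5-iodo-3-methylpenta-2,4-dien-1-ol
Product: 12 tributyl[(2E,4E)-5-iodo-3-methylpenta-2,4-dien-1-yl]phosphonium bromide, via iododienyl bromide 11 (not isolated)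
Conditions: PBr3 (0.4 equiv), Et2O, −20 → 0 °C; aq. NaHCO3 wash; then n-Bu3P, MeCN, rt
Reagents that add atoms: phosphorus tribromide, BrP(Br)Br; tributylphosphine, CCCCP(CCCC)CCCC
Why: The same allylic bromination and phosphine quaternisation as in step 3; the vinyl iodide is inert to both reagents and both double bonds keep their E geometry.

Step 6
Reactants: 8 tributyl[(2E)-3-methylpent-2-en-4-yn-1-yl]phosphonium bromide; 13 (2E,4E,6E)-2,7-dimethylocta-2,4,6-trienedial (2 equiv)
Product: 15 (2E,4E,6E,8E,10E)-2,7,11-trimethyltrideca-2,4,6,8,10-pentaen-12-ynal, via enynyl ylide 14 (not isolated)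
Conditions: KOt-Bu (1.0 equiv), THF, −78 °C; then add to 13 (2 equiv), −78 → 0 °C
Reagents that add atoms: none
Why: Wittig olefination with an allylic trialkylphosphonium ylide gives the new C-11=C-12 bond with high E selectivity, so no iodine equilibration (which would scramble the 9E enyne) is needed, and the excess dialdehyde holds the reaction at mono-olefination.

Step 7
Reactants: 15 (2E,4E,6E,8E,10E)-2,7,11-trimethyltrideca-2,4,6,8,10-pentaen-12-ynal; 12 tributyl[(2E,4E)-5-iodo-3-methylpenta-2,4-dien-1-yl]phosphonium bromide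
Product: 17 (1E,3E,5E,7E,9E,11E,13E,15E)-1-iodo-3,7,12,16-tetramethyloctadeca-1,3,5,7,9,11,13,15-octaen-17-yne, via iododienyl ylide 16 (not isolated)
Conditions: KOt-Bu (1.0 equiv), THF, −78 °C; then 15, −78 → 0 °C
Reagents that add atoms: none
Why: A second E-selective Wittig olefination with an allylic tributylphosphonium ylide forms C-11'=C-12'; at −78 °C the E-vinyl iodide and the terminal alkyne (far less acidic than the phosphonium salt) survive the single equivalent of base.

Step 8
Reactants: 17 (1E,3E,5E,7E,9E,11E,13E,15E)-1-iodo-3,7,12,16-tetramethyloctadeca-1,3,5,7,9,11,13,15-octaen-17-yne; 5 (6Z)-6-ethylidene-3,3-dimethyloxan-2-one (2.5 equiv)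
Product: 21 7,8-didehydro-β,β-carotene-4,4'-dione, via dilithio polyene 18 (not isolated), via ring-opened bis-enolate 19 (not isolated), via bis-aldolate 20 (not isolated)
Conditions: t-BuLi (3.05 equiv), THF/Et2O, −78 °C; cannulate into 5 (2.5 equiv), THF, −78 → −20 °C; then t-BuOH, KOt-Bu (20 mol %), 0 °C → rt
Reagents that add atoms: none
Why: Proposed new method: each carbanion terminus of 18 attacks the enol-ester carbonyl of 5, and the tetrahedral intermediate collapses to a ketone (ynone at the ring A end, dienone at the ring B end) plus a regiodefined lithium Z-enolate six atoms away, which closes by 6-(enolendo)-exo-trig aldol addition before a second carbanion can add, and base-mediated E1cB loss of LiOH then gives both conjugated 2,6,6-trimethyl-3-oxocyclohex-1-enyl rings in one operation; the closest known chemistry is the Fujimoto–Belleau annulation (organometallic plus enol lactone, then aldol condensation) together with the generation of specific enolates by cleaving enol esters with organolithiums, and no stereocentre survives the step.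

Step 9
Reactants: 21 7,8-didehydro-β,β-carotene-4,4'-dione
Product: 23 (3S,3'S)-3,3'-dihydroxy-7,8-didehydro-β,β-carotene-4,4'-dione, via disodium bis-dienolate 22 (not isolated)
Conditions: NaN(SiMe3)2 (2.3 equiv), THF, −78 °C; then (+)-(camphorsulfonyl)oxaziridine (3 equiv), −78 → −50 °C; AcOH quench
Reagents that add atoms: (+)-(2R,8aS)-(10-camphorsulfonyl)oxaziridine, O=S1(=O)C[C@@]23CC[C@@H](C2(C)C)C[C@@]3(O4)N14
Why: Davis enolate oxidation, in which kinetic deprotonation at C-3 and C-3' (the only enolisable positions) gives the cross-conjugated dienolates and oxygen transfer from the enantiopure N-sulfonyloxaziridine sets 3S and 3'S under reagent control, the minor 3R,3'S diastereomer being removed by chromatography.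

Step 10
Reactants: 23 (3S,3'S)-3,3'-dihydroxy-7,8-didehydro-β,β-carotene-4,4'-dione
Product: 24 (3S,4S,3'S,4'S)-7,8-didehydro-β,β-carotene-3,4,3',4'-tetrol
Conditions: Me4NBH(OAc)3 (8 equiv), MeCN/THF, AcOH (10 equiv), −30 → 0 °C; aq. NaHCO3
Reagents that add atoms: none
Why: Evans–Saksena hydroxyl-directed reduction, in which each 3-hydroxyl exchanges an acetate on boron and delivers hydride to the neighbouring C-4 carbonyl on its own face, so the new 4-hydroxyl ends up trans to it (3S,4S and 3'S,4'S), while the polyene and the alkyne are left untouched.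

**Compound list**

1 | isobutyric acid | CC(C)C(=O)O | starting material
2 | 5-bromopent-2-yne | CC#CCCBr | starting material
3 | isobutyric acid dianion (dilithium 2-methylprop-1-ene-1,1-diolate) | CC(C)=C(O[Li])O[Li] | intermediate
4 | 2,2-dimethylhept-5-ynoic acid | CC#CCCC(C)(C)C(=O)O | intermediate
5 | (6Z)-6-ethylidene-3,3-dimethyloxan-2-one | C/C=C1/CCC(C)(C)C(=O)O1 | intermediate
6 | (2E)-3-methylpent-2-en-4-yn-1-ol | C#C/C(C)=C/CO | starting material
7 | (3E)-5-bromo-3-methylpent-3-en-1-yne | C#C/C(C)=C/CBr | intermediate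
8 | tributyl[(2E)-3-methylpent-2-en-4-yn-1-yl]phosphonium bromide | C#C/C(C)=C/C[P+](CCCC)(CCCC)CCCC.[Br-] | intermediate
9 | (2E,4E)-3-methyl-5-(tributylstannyl)penta-2,4-dien-1-ol | CCCC[Sn](CCCC)(CCCC)/C=C/C(C)=C/CO | intermediate
10 | (2E,4E)-5-iodo-3-methylpenta-2,4-dien-1-ol | I/C=C/C(C)=C/CO | intermediate
11 | (1E,3E)-5-bromo-1-iodo-3-methylpenta-1,3-diene | I/C=C/C(C)=C/CBr | intermediate
12 | tributyl[(2E,4E)-5-iodo-3-methylpenta-2,4-dien-1-yl]phosphonium bromide | I/C=C/C(C)=C/C[P+](CCCC)(CCCC)CCCC.[Br-] | intermediate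
13 | (2E,4E,6E)-2,7-dimethylocta-2,4,6-trienedial | O=C/C(C)=C/C=C/C=C(C)/C=O | starting material
14 | tributyl[(2E)-3-methylpent-2-en-4-yn-1-ylidene]phosphorane | C#C/C(C)=C/C=P(CCCC)(CCCC)CCCC | intermediate
15 | (2E,4E,6E,8E,10E)-2,7,11-trimethyltrideca-2,4,6,8,10-pentaen-12-ynal | O=C/C(C)=C/C=C/C=C(C)/C=C/C=C(C)/C#C | intermediate
16 | tributyl[(2E,4E)-5-iodo-3-methylpenta-2,4-dien-1-ylidene]phosphorane | I/C=C/C(C)=C/C=P(CCCC)(CCCC)CCCC | intermediate
17 | (1E,3E,5E,7E,9E,11E,13E,15E)-1-iodo-3,7,12,16-tetramethyloctadeca-1,3,5,7,9,11,13,15-octaen-17-yne | I/C=C/C(C)=C/C=C/C(C)=C/C=C/C=C(C)/C=C/C=C(C)/C#C | intermediate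
18 | 1,18-dilithio derivative of 17 (alkenyllithium at C-1, lithium acetylide at C-18) | [Li]/C=C/C(C)=C/C=C/C(C)=C/C=C/C=C(C)/C=C/C=C(C)/C#C[Li] | intermediate
19 | ring-opened bis-enolate: dilithium bis(Z-enolate) of 6,6,10,14,19,23,27,27-octamethyldotriaconta-8,10,12,14,16,18,20,22-octaen-24-yne-3,7,26,30-tetrone, enolised at both ethyl ketones | C/C=C(O[Li])/CCC(C)(C)C(=O)C#C/C(C)=C/C=C/C(C)=C/C=C/C=C(C)/C=C/C=C(C)/C=C/C(=O)C(C)(C)CC/C(O[Li])=C/C | intermediate
20 | bis-aldolate: dilithium salt of 6,6'-dihydroxy-5,6,5',6'-tetrahydro-7,8-didehydro-β,β-carotene-4,4'-dione (diastereomer mixture) | CC1C(=O)CCC(C)(C)C1(O[Li])C#C/C(C)=C/C=C/C(C)=C/C=C/C=C(C)/C=C/C=C(C)/C=C/C1(O[Li])C(C)C(=O)CCC1(C)C | intermediate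
21 | 7,8-didehydro-β,β-carotene-4,4'-dione (7,8-didehydrocanthaxanthin) | CC1=C(C#C/C(C)=C/C=C/C(C)=C/C=C/C=C(C)/C=C/C=C(C)/C=C/C2=C(C)C(=O)CCC2(C)C)C(C)(C)CCC1=O | intermediate
22 | disodium 3,4:3',4'-bis-dienolate of 21 | CC1=C(C#C/C(C)=C/C=C/C(C)=C/C=C/C=C(C)/C=C/C=C(C)/C=C/C2=C(C)C(O[Na])=CCC2(C)C)C(C)(C)CC=C1O[Na] | intermediate
23 | (3S,3'S)-3,3'-dihydroxy-7,8-didehydro-β,β-carotene-4,4'-dione (7,8-didehydroastaxanthin) | CC1=C(C#C/C(C)=C/C=C/C(C)=C/C=C/C=C(C)/C=C/C=C(C)/C=C/C2=C(C)C(=O)[C@@H](O)CC2(C)C)C(C)(C)C[C@H](O)C1=O | intermediate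
24 | (3S,4S,3'S,4'S)-7,8-didehydro-β,β-carotene-3,4,3',4'-tetrol | CC1=C(C#C/C(C)=C/C=C/C(C)=C/C=C/C=C(C)/C=C/C=C(C)/C=C/C2=C(C)[C@H](O)[C@@H](O)CC2(C)C)C(C)(C)C[C@H](O)[C@H]1O | target

**Step count and risks**

Total step count: 10. Longest linear sequence: 6 steps (6 → 8 or 10/12 → 15 or 17 → 21 → 23 → 24; that is steps 3, 6, 7, 8, 9, 10 or steps 4, 5, 7, 8, 9, 10).

The three steps most likely to fail are 8, 9 and 10.

Step 8 (double annulation). The risks are decomposition or over-addition of the dilithio polyene 18 and an incomplete aldol closure at the ring B end. The fallback sets out from 17 (with 5 as the source of the C9 unit) and comes back at 21. It makes the two carbon–carbon bonds by aldehyde additions and keeps the double ring closure as a separate operation. i-Bu2AlH (1 equiv, CH2Cl2, −78 °C) reduces 5 to 2,2-dimethyl-5-oxoheptanal F1. A Nozaki–Hiyama–Kishi coupling of 17 with F1 (CrCl2, NiCl2 cat., DMSO, rt) gives the allylic alcohol 7-hydroxy-6,6,10,14,19,23-hexamethylpentacosa-8,10,12,14,16,18,20,22-octaen-24-yn-3-one F2. Its terminal alkyne is added to a second equivalent of F1 with Zn(OTf)2 and Et3N (toluene, rt) to give 7,26-dihydroxy-6,6,10,14,19,23,27,27-octamethyldotriaconta-8,10,12,14,16,18,20,22-octaen-24-yne-3,30-dione F3. MnO2 (CH2Cl2, rt) oxidises both carbinols to 6,6,10,14,19,23,27,27-octamethyldotriaconta-8,10,12,14,16,18,20,22-octaen-24-yne-3,7,26,30-tetrone F4. KOt-Bu in t-BuOH/THF (0 °C → rt) then closes ring A and ring B together by double aldol condensation to 21.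

Step 9 (double asymmetric hydroxylation). The risks are modest enantioselectivity at a methylene enolate and over-oxidation to the diosphenol. The fallback sets out from 21 and comes back at 23. It delivers the oxygen to an isolated silyl dienol ether with a chiral dioxirane (asymmetric Rubottom-type oxidation). NaN(SiMe3)2 then Et3SiCl (THF, −78 °C) gives the 3,4:3',4'-bis(triethylsilyl dienol ether) of 21 F5. Its two electron-rich enol-ether double bonds are epoxidised with 1,2:4,5-di-O-isopropylidene-β-L-erythro-2,3-hexodiulo-2,6-pyranose and KHSO5 (MeCN/dimethoxymethane, pH 10.5 buffer, 0 °C; the D-fructose-derived antipode if the other sense is needed), and hydrolysis of the silyloxy epoxides on work-up gives 23.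

Step 10 (trans-selective reduction). The risks are sluggish reduction of the strongly conjugated C-4 carbonyls and acid lability of the polyenylic 4-carbinols. The fallback sets out from 23 and comes back at 24. It replaces internal delivery by reagent-controlled external hydride on the O-silylated ketol. t-BuMe2SiCl and imidazole (DMF, rt) give the 3,3'-bis(tert-butyldimethylsilyl) ether of 23 F6. Corey–Bakshi–Shibata reduction with (S)-1-methyl-3,3-diphenyltetrahydro-1H,3H-pyrrolo[1,2-c][1,3,2]oxazaborole and catecholborane (toluene, −78 °C) is expected to give the 4S,4'S carbinols, on the premise that the tetrasubstituted enone arm acts as the large group. This gives the 3,3'-bis(tert-butyldimethylsilyl) ether of 24 F7, and n-Bu4NF (THF, 0 °C) frees 24.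

**Further compounds**

F1 | step 8 | 2,2-dimethyl-5-oxoheptanal | CCC(=O)CCC(C)(C)C=O
F2 | step 8 | 7-hydroxy-6,6,10,14,19,23-hexamethylpentacosa-8,10,12,14,16,18,20,22-octaen-24-yn-3-one (all-E) | CCC(=O)CCC(C)(C)C(O)/C=C/C(C)=C/C=C/C(C)=C/C=C/C=C(C)/C=C/C=C(C)/C#C
F3 | step 8 | 7,26-dihydroxy-6,6,10,14,19,23,27,27-octamethyldotriaconta-8,10,12,14,16,18,20,22-octaen-24-yne-3,30-dione (all-E) | CCC(=O)CCC(C)(C)C(O)/C=C/C(C)=C/C=C/C(C)=C/C=C/C=C(C)/C=C/C=C(C)/C#CC(O)C(C)(C)CCC(=O)CC
F4 | step 8 | 6,6,10,14,19,23,27,27-octamethyldotriaconta-8,10,12,14,16,18,20,22-octaen-24-yne-3,7,26,30-tetrone (all-E) | CCC(=O)CCC(C)(C)C(=O)/C=C/C(C)=C/C=C/C(C)=C/C=C/C=C(C)/C=C/C=C(C)/C#CC(=O)C(C)(C)CCC(=O)CC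
F5 | step 9 | 3,4:3',4'-bis(triethylsilyl dienol ether) of 21 | CC1=C(C#C/C(C)=C/C=C/C(C)=C/C=C/C=C(C)/C=C/C=C(C)/C=C/C2=C(C)C(O[Si](CC)(CC)CC)=CCC2(C)C)C(C)(C)CC=C1O[Si](CC)(CC)CC
F6 | step 10 | 3,3'-bis(tert-butyldimethylsilyl) ether of 23 | CC1=C(C#C/C(C)=C/C=C/C(C)=C/C=C/C=C(C)/C=C/C=C(C)/C=C/C2=C(C)C(=O)[C@@H](O[Si](C)(C)C(C)(C)C)CC2(C)C)C(C)(C)C[C@H](O[Si](C)(C)C(C)(C)C)C1=O
F7 | step 10 | 3,3'-bis(tert-butyldimethylsilyl) ether of 24 | CC1=C(C#C/C(C)=C/C=C/C(C)=C/C=C/C=C(C)/C=C/C=C(C)/C=C/C2=C(C)[C@H](O)[C@@H](O[Si](C)(C)C(C)(C)C)CC2(C)C)C(C)(C)C[C@H](O[Si](C)(C)C(C)(C)C)[C@H]1O
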